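**Plan**

- Retrosynthesis: the eight phenols are carried as benzyl ethers. The first cut is the C4–C4a bond of lactone A (the unit with four ring oxygens, unprimed atoms), which leads back to aryl ester 23 of an (E)-2-substituted cinnamic acid. The next cuts are the ester bond O1–C2 (phenol 9 + acid 22) and then C3'–C4' and O1'–C2' of lactone B (primed atoms), giving an ortho-quinone methide and Stobbe half-ester 13.
- Forward: phenol 9 is made in five steps from 2,3,4-trihydroxybenzaldehyde; lactone B is built first by an enantioselective Michael addition–lactonisation; the tert-butyl ester is exchanged for the ester of 9; lactone A is closed last; hydrogenolysis ends the route.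
- Enabling feature: in ring A, C4 is both β to the lactone carbonyl C2 and benzylic to a para-oxygenated phenyl ring, so activation of C2=O turns it into a stabilised cation. C4a is the only C–H of the pentaoxygenated benzene ring, ortho to O1 and ortho/para to two ether oxygens, and closes a six-membered ring through O1–C2–C3.
- Stereochemistry: C4' comes from the chiral isothiourea; C3' from equilibration to trans; C4 from allylic 1,3-strain exerted by C3' (the arene adds anti to C4'); C3 from kinetic protonation of the ring A enol anti to the C4 aryl group (cis). The neutral final deprotection preserves it.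

Key step: step 12

Remark on the chemistry: the target is read as lactone A 3,4-cis (3S,4R) and lactone B 3,4-trans (3S,4S); trans is taken as the thermodynamic and cis as the kinetic arrangement of a 3,4-disubstituted 4-aryl-dihydrocoumarin, and the sense of induction of the isothiourea in step 9 is assigned by analogy, the mirror-image catalyst being taken if the 4R series formed.

**Step 1**
Reactants: 1 2,3,4-trihydroxybenzaldehyde
Product: 2 2,3,4-tris(benzyloxy)benzaldehyde
Conditions: BnBr (3.3 equiv), K2CO3, DMF, 60 °C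
Reagents that add atoms: benzyl bromide, BrCc1ccccc1
Why: Williamson ether synthesis: all three phenoxides are O-benzylated, the hydrogen-bonded 2-hydroxyl being driven to completion by excess bromide and warming.

**Step 2**
Reactants: 2 2,3,4-tris(benzyloxy)benzaldehyde
Product: 4 2,3,4-tris(benzyloxy)phenol, via 2,3,4-tris(benzyloxy)phenyl formate 3 (not isolated)
Conditions: mCPBA, CH2Cl2, 0 °C to rt; then MeOH, HCl (cat.), rt
Reagents that add atoms: 3-chloroperoxybenzoic acid (mCPBA), OOC(=O)c1cccc(Cl)c1
Why: Baeyer–Villiger (Dakin-type) oxidation: the electron-rich aryl group with ortho and para ether oxygens migrates in preference to hydride to give formate 3, which acid-catalysed methanolysis converts into the phenol.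

**Step 3**
Reactants: 4 2,3,4-tris(benzyloxy)phenol
Product: 5 1,2,3,4-tetrakis(benzyloxy)benzene
Conditions: BnBr (1.2 equiv), K2CO3, DMF, rt
Reagents that add atoms: benzyl bromide, BrCc1ccccc1
Why: Williamson ether synthesis on the single free phenol gives the symmetrical tetraether, whose two remaining ring positions are equivalent.

**Step 4**
Reactants: 5 1,2,3,4-tetrakis(benzyloxy)benzene
Product: 7 2,3,4,5-tetrakis(benzyloxy)benzaldehyde, via aryl iminium chloride 6 (not isolated)
Conditions: POCl3, DMF, 80 °C; then aq. NaOAc, rt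
Reagents that add atoms: N,N-dimethylformamide, CN(C)C=O; water, O
Why: Vilsmeier–Haack formylation: the chloroiminium electrophile attacks one of the two equivalent C–H positions, each ortho and para to an ether oxygen, and iminium 6 is hydrolysed on work-up.

**Step 5**
Reactants: 7 2,3,4,5-tetrakis(benzyloxy)benzaldehyde
Product: 9 2,3,4,5-tetrakis(benzyloxy)phenol, via 2,3,4,5-tetrakis(benzyloxy)phenyl formate 8 (not isolated)
Conditions: mCPBA, CH2Cl2, 0 °C to rt; then MeOH, HCl (cat.), rt
Reagents that add atoms: 3-chloroperoxybenzoic acid (mCPBA), OOC(=O)c1cccc(Cl)c1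
Why: Baeyer–Villiger (Dakin-type) oxidation and methanolysis of the formate, as in step 2, should deliver the pentaoxygenated phenol whose only ring C–H is ortho to the free hydroxyl.

**Step 6**
Reactants: 10 di-tert-butyl succinate; 11 4-(benzyloxy)benzaldehyde
Product: 13 (3E)-4-[4-(benzyloxy)phenyl]-3-(tert-butoxycarbonyl)but-3-enoic acid, via paraconate lactone 12 (not isolated)
Conditions: KOtBu (1.2 equiv), tBuOH, 60 °C; then aq. HCl, 0 °C
Reagents that add atoms: none
Why: Stobbe condensation: aldol addition of the succinate enolate, lactonisation to paraconate 12 and E1cB ring opening give the half-ester with the free acid on the CH2 carbon and the E alkene (aryl trans to the retained ester) under thermodynamic control.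

**Step 7**
Reactants: 14 3,5-bis(benzyloxy)phenol
Product: 15 2,4-bis(benzyloxy)-6-hydroxybenzaldehyde
Conditions: (CH2O)n, MgCl2, Et3N, MeCN, reflux
Reagents that add atoms: paraformaldehyde (as formaldehyde), C=O
Why: Casnati–Skattebøl ortho-formylation through the magnesium phenoxide is ortho-specific, and the two ortho positions of 14 are equivalent, so a single salicylaldehyde should result.

**Step 8**
Reactants: 15 2,4-bis(benzyloxy)-6-hydroxybenzaldehyde; 16 4-(benzyloxy)phenylmagnesium bromide
Product: 18 3,5-bis(benzyloxy)-2-{[4-(benzyloxy)phenyl](4-methylbenzenesulfonyl)methyl}phenol (racemic), via benzhydrol 17 (not isolated)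
Conditions: 16 (2.2 equiv), THF, 0 °C; aq. NH4Cl; then sodium 4-methylbenzenesulfinate, HCO2H, CH2Cl2/H2O, rt
Reagents that add atoms: sodium 4-methylbenzenesulfinate, [Na+].[O-]S(=O)c1ccc(C)cc1
Why: Grignard addition to the magnesium salt of the salicylaldehyde (the first equivalent is consumed by the phenol) gives acid-labile benzhydrol 17, which ionises in aqueous formic acid to the ortho-quinone methide and is trapped at sulfur by sulfinate (SN1-type substitution) to give the bench-stable racemic sulfone.

**Step 9**
Reactants: 13 (3E)-4-[4-(benzyloxy)phenyl]-3-(tert-butoxycarbonyl)but-3-enoic acid; 18 the sulfone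
Product: 21 tert-butyl (2E)-2-{(3S,4S)-5,7-bis(benzyloxy)-4-[4-(benzyloxy)phenyl]-2-oxochroman-3-yl}-3-[4-(benzyloxy)phenyl]prop-2-enoate, via mixed pivalic anhydride 19 (not isolated), via ortho-quinone methide 20 (not isolated)
Conditions: PivCl (1.0 equiv), iPr2NEt, CH2Cl2, 0 °C; then 18, (2S,3R)-HyperBTM [(2S,3R)-3-isopropyl-2-phenyl-3,4-dihydro-2H-benzo[4,5]thiazolo[3,2-a]pyrimidine] (10 mol %), iPr2NEt, 0 °C to rt
Reagents that add atoms: none
Why: Isothiourea-catalysed Michael addition–lactonisation (formal [4+2] annulation of a C1-ammonium enolate): anhydride 19 acylates the catalyst, the derived ammonium dienolate adds through its α-carbon to quinone methide 20 released from 18 by base, and the phenoxide lactonises with catalyst turnover; the catalyst-shielded enolate face and the closed transition state should set C4 as S, while the acidic C3–H equilibrates under the amine base to the trans (3S,4S) arrangement.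

**Step 10**
Reactants: 21 the tert-butyl ester
Product: 22 (2E)-2-{(3S,4S)-5,7-bis(benzyloxy)-4-[4-(benzyloxy)phenyl]-2-oxochroman-3-yl}-3-[4-(benzyloxy)phenyl]prop-2-enoic acid
Conditions: TFA/CH2Cl2 (1:4), 0 °C
Reagents that add atoms: none
Why: Acidolysis of the tert-butyl ester (AAL1 cleavage with loss of isobutene) should leave the aryl lactone, the benzyl ethers and the alkene untouched, and the C3 centre stays in its thermodynamically preferred trans arrangement.

**Step 11**
Reactants: 22 the acid; 9 2,3,4,5-tetrakis(benzyloxy)phenol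
Product: 23 2,3,4,5-tetrakis(benzyloxy)phenyl (2E)-2-{(3S,4S)-5,7-bis(benzyloxy)-4-[4-(benzyloxy)phenyl]-2-oxochroman-3-yl}-3-[4-(benzyloxy)phenyl]prop-2-enoate
Conditions: N,N'-diisopropylcarbodiimide, 4-(dimethylamino)pyridine (cat.), CH2Cl2, 0 °C to rt
Reagents that add atoms: none
Why: Steglich esterification (carbodiimide activation with acyl transfer through the acylpyridinium) joins the hindered acid to the phenol oxygen, the only nucleophilic site of 9, without touching the stereocentres.

**Step 12**
Reactants: 23 the aryl ester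
Product: 25 (3S,4R)-5,6,7,8-tetrakis(benzyloxy)-4-[4-(benzyloxy)phenyl]-3-{(3S,4S)-5,7-bis(benzyloxy)-4-[4-(benzyloxy)phenyl]-2-oxochroman-3-yl}chroman-2-one, via ring A lactone enol 24 (not isolated)
Conditions: Sc(OTf)3 (10 mol %), HFIP/CH2Cl2 (1:3), −20 to 0 °C; pH 7 buffer at 0 °C
Reagents that add atoms: none
Why: Sc(OTf)3 in the ionising solvent activates the aryl ester carbonyl C2, so that C4 becomes a para-benzyloxy-stabilised benzylic cation (an O-alkylated para-quinone methide) that is attacked by C4a, and loss of the arenium proton gives lactone enol 24, which ketonises in the flask. The closest known reaction type is the acid-promoted intramolecular Friedel–Crafts conjugate addition (hydroarylation) of aryl cinnamates to 4-aryl-3,4-dihydrocoumarins. Ring A closes in a 6-endo-trig mode with respect to the C3=C4 alkene, through the O1–C2–C3 tether. C4 is controlled by allylic 1,3-strain: the C3'–H bond of lactone B eclipses the alkene on the side of the cis aryl group, C2' and C4' then flank the two faces, and the arene should add anti to the bulkier diarylmethine carbon C4', which corresponds to 4R. C3 is set by kinetic protonation of enol 24 on the face opposite the C4 aryl group, which is held pseudoaxial by the peri C5 benzyloxy group, so that H3 ends trans to the aryl group and the 3,4-cis (3S,4R) lactone results. The step needs regioselectivity (secured by the single C–H of the arene), chemoselectivity over the arene of ring B (which could only close a strained seven-membered bridge) and kinetic control at C3 (catalytic acid, low temperature, neutral quench).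

**Step 13**
Reactants: 25 the octabenzyl bis-lactone
Product: 26 (3S,4R)-3-[(3S,4S)-5,7-dihydroxy-4-(4-hydroxyphenyl)-2-oxochroman-3-yl]-5,6,7,8-tetrahydroxy-4-(4-hydroxyphenyl)chroman-2-one
Conditions: H2 (1 atm), 10% Pd/C, THF/EtOAc, rt; filtration and concentration under argon
Reagents that add atoms: none
Why: Catalytic hydrogenolysis cleaves all eight benzyl ethers under neutral conditions, so neither lactone is opened and the kinetically set cis C3–H of ring A, which is α to an aryl ester carbonyl, should not epimerise.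

**Compound list**

1 | 2,3,4-trihydroxybenzaldehyde | O=Cc1ccc(O)c(O)c1O | starting material
2 | 2,3,4-tris(benzyloxy)benzaldehyde | O=Cc1ccc(OCc2ccccc2)c(OCc2ccccc2)c1OCc1ccccc1 | intermediate
3 | 2,3,4-tris(benzyloxy)phenyl formate (not isolated) | O=COc1ccc(OCc2ccccc2)c(OCc2ccccc2)c1OCc1ccccc1 | intermediate
4 | 2,3,4-tris(benzyloxy)phenol | Oc1ccc(OCc2ccccc2)c(OCc2ccccc2)c1OCc1ccccc1 | intermediate
5 | 1,2,3,4-tetrakis(benzyloxy)benzene | c1cc(OCc2ccccc2)c(OCc2ccccc2)c(OCc2ccccc2)c1OCc1ccccc1 | intermediate
6 | N-[2,3,4,5-tetrakis(benzyloxy)benzylidene]-N-methylmethanaminium chloride (aryl iminium chloride, not isolated) | C[N+](C)=Cc1cc(OCc2ccccc2)c(OCc2ccccc2)c(OCc2ccccc2)c1OCc1ccccc1.[Cl-] | intermediate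
7 | 2,3,4,5-tetrakis(benzyloxy)benzaldehyde | O=Cc1cc(OCc2ccccc2)c(OCc2ccccc2)c(OCc2ccccc2)c1OCc1ccccc1 | intermediate
8 | 2,3,4,5-tetrakis(benzyloxy)phenyl formate (not isolated) | O=COc1cc(OCc2ccccc2)c(OCc2ccccc2)c(OCc2ccccc2)c1OCc1ccccc1 | intermediate
9 | 2,3,4,5-tetrakis(benzyloxy)phenol | Oc1cc(OCc2ccccc2)c(OCc2ccccc2)c(OCc2ccccc2)c1OCc1ccccc1 | intermediate
10 | di-tert-butyl succinate | CC(C)(C)OC(=O)CCC(=O)OC(C)(C)C | starting material
11 | 4-(benzyloxy)benzaldehyde | O=Cc1ccc(OCc2ccccc2)cc1 | starting material
12 | tert-butyl 2-[4-(benzyloxy)phenyl]-5-oxooxolane-3-carboxylate (paraconate lactone, racemic mixture of diastereomers, not isolated) | CC(C)(C)OC(=O)C1CC(=O)OC1c1ccc(OCc2ccccc2)cc1 | intermediate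
13 | (3E)-4-[4-(benzyloxy)phenyl]-3-(tert-butoxycarbonyl)but-3-enoic acid | OC(=O)C/C(=C\c1ccc(OCc2ccccc2)cc1)C(=O)OC(C)(C)C | intermediate
14 | 3,5-bis(benzyloxy)phenol | Oc1cc(OCc2ccccc2)cc(OCc2ccccc2)c1 | starting material
15 | 2,4-bis(benzyloxy)-6-hydroxybenzaldehyde | O=Cc1c(O)cc(OCc2ccccc2)cc1OCc1ccccc1 | intermediate
16 | 4-(benzyloxy)phenylmagnesium bromide | Br[Mg]c1ccc(OCc2ccccc2)cc1 | starting material
17 | 3,5-bis(benzyloxy)-2-{[4-(benzyloxy)phenyl](hydroxy)methyl}phenol (benzhydrol, racemic, not isolated) | OC(c1ccc(OCc2ccccc2)cc1)c1c(O)cc(OCc2ccccc2)cc1OCc1ccccc1 | intermediate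
18 | 3,5-bis(benzyloxy)-2-{[4-(benzyloxy)phenyl](4-methylbenzenesulfonyl)methyl}phenol (racemic) | Cc1ccc(cc1)S(=O)(=O)C(c1ccc(OCc2ccccc2)cc1)c1c(O)cc(OCc2ccccc2)cc1OCc1ccccc1 | intermediate
19 | mixed anhydride of 13 with pivalic acid (not isolated) | CC(C)(C)C(=O)OC(=O)C/C(=C\c1ccc(OCc2ccccc2)cc1)C(=O)OC(C)(C)C | intermediate
20 | (6Z)-3,5-bis(benzyloxy)-6-[4-(benzyloxy)benzylidene]cyclohexa-2,4-dien-1-one (ortho-quinone methide, not isolated) | O=C1C=C(OCc2ccccc2)C=C(OCc2ccccc2)/C1=C/c1ccc(OCc2ccccc2)cc1 | intermediate
21 | tert-butyl (2E)-2-{(3S,4S)-5,7-bis(benzyloxy)-4-[4-(benzyloxy)phenyl]-2-oxochroman-3-yl}-3-[4-(benzyloxy)phenyl]prop-2-enoate | O=C1Oc2cc(OCc3ccccc3)cc(OCc3ccccc3)c2[C@H](c2ccc(OCc3ccccc3)cc2)[C@H]1/C(=C\c1ccc(OCc2ccccc2)cc1)C(=O)OC(C)(C)C | intermediate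
22 | (2E)-2-{(3S,4S)-5,7-bis(benzyloxy)-4-[4-(benzyloxy)phenyl]-2-oxochroman-3-yl}-3-[4-(benzyloxy)phenyl]prop-2-enoic acid | O=C1Oc2cc(OCc3ccccc3)cc(OCc3ccccc3)c2[C@H](c2ccc(OCc3ccccc3)cc2)[C@H]1/C(=C\c1ccc(OCc2ccccc2)cc1)C(O)=O | intermediate
23 | 2,3,4,5-tetrakis(benzyloxy)phenyl (2E)-2-{(3S,4S)-5,7-bis(benzyloxy)-4-[4-(benzyloxy)phenyl]-2-oxochroman-3-yl}-3-[4-(benzyloxy)phenyl]prop-2-enoate | O=C1Oc2cc(OCc3ccccc3)cc(OCc3ccccc3)c2[C@H](c2ccc(OCc3ccccc3)cc2)[C@H]1/C(=C\c1ccc(OCc2ccccc2)cc1)C(=O)Oc1cc(OCc2ccccc2)c(OCc2ccccc2)c(OCc2ccccc2)c1OCc1ccccc1 | intermediate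
24 | ring A lactone enol of 25 (2-hydroxy-4H-chromene tautomer, C4 configured as in 25, not isolated) | OC1=C([C@H]2C(=O)Oc3cc(OCc4ccccc4)cc(OCc4ccccc4)c3[C@@H]2c2ccc(OCc3ccccc3)cc2)[C@H](c2ccc(OCc3ccccc3)cc2)c2c(OCc3ccccc3)c(OCc3ccccc3)c(OCc3ccccc3)c(OCc3ccccc3)c2O1 | intermediate
25 | (3S,4R)-5,6,7,8-tetrakis(benzyloxy)-4-[4-(benzyloxy)phenyl]-3-{(3S,4S)-5,7-bis(benzyloxy)-4-[4-(benzyloxy)phenyl]-2-oxochroman-3-yl}chroman-2-one | O=C1Oc2c(OCc3ccccc3)c(OCc3ccccc3)c(OCc3ccccc3)c(OCc3ccccc3)c2[C@@H](c2ccc(OCc3ccccc3)cc2)[C@H]1[C@H]1C(=O)Oc2cc(OCc3ccccc3)cc(OCc3ccccc3)c2[C@@H]1c1ccc(OCc2ccccc2)cc1 | intermediate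
26 | (3S,4R)-3-[(3S,4S)-5,7-dihydroxy-4-(4-hydroxyphenyl)-2-oxochroman-3-yl]-5,6,7,8-tetrahydroxy-4-(4-hydroxyphenyl)chroman-2-one | O=C1Oc2c(O)c(O)c(O)c(O)c2[C@@H](c2ccc(O)cc2)[C@H]1[C@H]1C(=O)Oc2cc(O)cc(O)c2[C@@H]1c1ccc(O)cc1 | target

**Total step count:** 13
**Longest linear sequence:** 8 steps (steps 1, 2, 3, 4, 5, 11, 12, 13)

**Steps most likely to fail**

Step 12. The kinetic cis relationship at C3 may be eroded by acid-catalysed enolisation of the product while unreacted 23 is still cyclising. Rotation about C3–C4 in the cation or addition to the wrong alkene face would give the C4 epimer, and the acid may also cleave or shift benzyl ethers. The fallback sets out from 23 and separates bond formation from protonation. 23 is treated with TMSOTf and 2,6-di-tert-butyl-4-methylpyridine in CH2Cl2 at −78 °C, so that the Friedel–Crafts conjugate addition (a silyl-triflate-mediated Mukaiyama–Michael-type closure with the arenium proton scavenged by the hindered base) stops at the ring A trimethylsilyl ketene acetal F1. F1 is then protonated in a separate operation at −78 °C with acetic acid and TBAF in THF (kinetic protonation of a silyl ketene acetal on the face opposite the C4 aryl group). This should give 25, where the route is rejoined, without the product ever meeting a strong acid.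

Step 9. Facial discrimination in the Michael addition may be insufficient, and because C3 equilibrates, every wrong-face addition ends as the enantiomer of 21, so the enantiomeric purity would fall with the diastereoselectivity. The fallback sets out from 13 and 18 and gives up asymmetric induction. The same Michael addition–lactonisation is run with the achiral isothiourea 3,4-dihydro-2H-pyrimido[2,1-b]benzothiazole to give the racemic trans lactone F2, which is resolved by preparative chromatography on a chiral stationary phase. The (3S,4S) enantiomer is 21, where the route is rejoined.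

Step 13. Hydrogenolysis of eight benzyl ethers on a crowded molecule may stall through catalyst poisoning by the partly deprotected polyphenol, and long reaction times invite air oxidation of the tetrahydroxyarene on work-up. The fallback sets out from 25 and replaces reduction by Lewis-acid debenzylation: BCl3 with pentamethylbenzene as benzyl-cation scavenger in CH2Cl2 at −78 °C, quenched cold. This should give 26 directly; no new compound is made on this way (F0).

**Further compounds**

F1 | step 12 | trimethylsilyl ketene acetal of ring A of 25 (2-trimethylsilyloxy-4H-chromene form, C4 configured as in 25) | C[Si](C)(C)OC1=C([C@H]2C(=O)Oc3cc(OCc4ccccc4)cc(OCc4ccccc4)c3[C@@H]2c2ccc(OCc3ccccc3)cc2)[C@H](c2ccc(OCc3ccccc3)cc2)c2c(OCc3ccccc3)c(OCc3ccccc3)c(OCc3ccccc3)c(OCc3ccccc3)c2O1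
F2 | step 9 | racemic trans form of 21 (both enantiomers written) | O=C1Oc2cc(OCc3ccccc3)cc(OCc3ccccc3)c2[C@H](c2ccc(OCc3ccccc3)cc2)[C@H]1/C(=C\c1ccc(OCc2ccccc2)cc1)C(=O)OC(C)(C)C.O=C1Oc2cc(OCc3ccccc3)cc(OCc3ccccc3)c2[C@@H](c2ccc(OCc3ccccc3)cc2)[C@@H]1/C(=C\c1ccc(OCc2ccccc2)cc1)C(=O)OC(C)(C)C
F0 | step 13 | none | none
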